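**Plan**
Numbering (each half, primes for the other half): cyclopropane C1–C2–C3; cyclopentene C1, C3, C4, C5, C10; cyclohexenone C5–C10; C11 is the ester-bearing quaternary carbon on C7 (C12 ester, C13 methyl); C14 is the methyl on C10; C15 is the CH2 between C4 and C11′.
Cuts, in order: both C9–O bonds. Then, in each half, C3–C1 and C3–C2 together, which opens cyclopentene and cyclopropane at once to a C3 carbene and a C10 vinyl group. Then both C4–C5 bonds, which opens the 12-membered ring to two identical monomers. Then C11–C15′, C7–C11 and C10–C1.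
Forward: a bought six-membered ring; a temporary enol-lactone ring put on and taken off; head-to-tail cyclodimerisation to the 12-membered ring; last, both cyclopentene/cyclopropane pairs in one flask.
Enabling feature: the two small rings share the C1–C3 bond, and C3 ends the linear dienone C8(=O)–C7=C6–C5=C4, cis on C4=C5 to quaternary C10. A carbene at C3 therefore sits five atoms from a vinyl group on C10, and one [2+1] addition closes both rings.
Stereochemistry: C10 comes from a copper-catalysed asymmetric conjugate addition, C11 from a palladium-catalysed asymmetric allylic alkylation, C1 and C3 from C10 in the key step, and C9 from equilibration to the equatorial alcohol. C2 symmetry follows from dimerising one enantiomer.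

Key step: step 10

Assumption: the sense of induction of the two chiral ligands is assigned by analogy with simpler substrates, and the antipodal ligand would be used if the opposite sense were found.

Step 1
Reactants: 1 3-methylcyclohex-2-en-1-one; 2 vinylmagnesium bromide
Product: 3 (S)-3-ethenyl-3-methylcyclohexan-1-one
Conditions: 2, Me2AlCl, THF, 0 °C; then 1, Cu(OTf)2 (5 mol %), chiral phosphinamine ligand (6 mol %), Et2O, −30 °C; aq HCl
Reagents that add atoms: none
Why: Copper-catalysed asymmetric conjugate addition of an alkenylalane to a β-substituted cyclic enone, in which the chiral ligand should choose the enone face and so set the quaternary centre C10 (CH3 and vinyl).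

Step 2
Reactants: 3 (S)-3-ethenyl-3-methylcyclohexan-1-one; 4 methyl 2-bromopropanoate
Product: 5 methyl 2-[(4S)-4-ethenyl-4-methyl-2-oxocyclohexyl]propanoate (mixture at C7 and C11)
Conditions: LiN(i-Pr)2, THF, −78 °C; 4, DMPU, −78 to 0 °C
Reagents that add atoms: none
Why: Kinetic enolate alkylation, in which the amide base removes the C7 proton remote from quaternary C10 and SN2 attack on the α-bromo ester joins C7 to C11; the two new centres need no control because C11 is reset in step 4 and C7 is erased in step 6.

Step 3
Reactants: 5 methyl 2-[(4S)-4-ethenyl-4-methyl-2-oxocyclohexyl]propanoate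
Product: 7 (6S)-6-ethenyl-3,6-dimethyl-4,5,6,7-tetrahydro-1-benzofuran-2(3H)-one, via keto acid 6 (not isolated)
Conditions: LiOH, THF/H2O, 23 °C; aq HCl; then Ac2O, NaOAc (cat.), 100 °C
Reagents that add atoms: none
Why: Saponification followed by cyclodehydration of a γ-keto acid to the endocyclic enol lactone (C7=C8), a temporary ring that makes C11–H acidic and fixes the geometry of the later enolate.

Step 4
Reactants: 7 (6S)-6-ethenyl-3,6-dimethyl-4,5,6,7-tetrahydro-1-benzofuran-2(3H)-one; 8 2,3-dichloroprop-1-ene
Product: 9 (3R,6S)-3-(2-chloroprop-2-en-1-yl)-6-ethenyl-3,6-dimethyl-4,5,6,7-tetrahydro-1-benzofuran-2(3H)-one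
Conditions: Pd2(dba)3·CHCl3 (2.5 mol %), (R,R)-N,N′-(cyclohexane-1,2-diyl)bis[2-(diphenylphosphanyl)benzamide] (7.5 mol %), Cs2CO3, THF, −20 °C
Reagents that add atoms: none
Why: Tsuji–Trost asymmetric allylic alkylation, in which zerovalent palladium ionises only the allylic C–Cl bond, the aromatic 2-furanolate of 7 attacks through its α-carbon, and the chiral pocket should choose the enolate face to set quaternary C11 (R) independently of remote C10.

Step 5
Reactants: 9 (3R,6S)-3-(2-chloroprop-2-en-1-yl)-6-ethenyl-3,6-dimethyl-4,5,6,7-tetrahydro-1-benzofuran-2(3H)-one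
Product: 10 methyl (2R)-4-chloro-2-[(4S)-4-ethenyl-4-methyl-2-oxocyclohexyl]-2-methylpent-4-enoate (mixture at C7)
Conditions: NaOMe (0.1 equiv), MeOH, 0 °C
Reagents that add atoms: methanol, CO
Why: Methanolysis of an activated enol ester, which takes out the temporary lactone and unveils the C12 methyl ester and the C8 ketone; the C7 centre formed on ketonisation is erased in step 6.

Step 6
Reactants: 10 methyl (2R)-4-chloro-2-[(4S)-4-ethenyl-4-methyl-2-oxocyclohexyl]-2-methylpent-4-enoate
Product: 11 methyl (2R)-4-chloro-2-[(4S)-4-ethenyl-4-methyl-6-oxocyclohex-1-en-1-yl]-2-methylpent-4-enoate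
Conditions: IBX, 4-methoxypyridine N-oxide, DMSO, 25 °C
Reagents that add atoms: none
Why: IBX dehydrogenation of a ketone to an enone, which can only give C6=C7 because the other α-carbon (C9) adjoins quaternary C10 and has no β-hydrogen.

Step 7
Reactants: 11 methyl (2R)-4-chloro-2-[(4S)-4-ethenyl-4-methyl-6-oxocyclohex-1-en-1-yl]-2-methylpent-4-enoate (two molecules)
Product: 14 12-membered bis(dienone) with C4=C5 and C6=C7 in each half (C3H3 cis to C10; C15 cis to C6; CH3 and vinyl on C10), via linear head-to-tail dimer 12 (not isolated), via unconjugated macrocycle 13 (not isolated)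
Conditions: Pd(OAc)2 (10 mol %), 2-dicyclohexylphosphino-2′,4′,6′-triisopropylbiphenyl (20 mol %), Cs2CO3, DMF, 90 °C, slow addition to 2 mM
Reagents that add atoms: none
Why: Proposed new method: Cs2CO3 should form the linear dienolate of 11 and zerovalent palladium should insert into the alkenyl C4–Cl bond; because the α-carbon C7 is blocked by the tertiary C11 group, C–C reductive elimination is channelled to the γ-carbon C5, first between two molecules (12) and then in the ring-closing sense (13), coupling within one monomer being excluded since it would give a bicyclo[3.3.1]nonane with bridgehead alkenes; the base then moves C4=C3 into conjugation (13 to 14), A(1,3) strain placing the small CH3 next to quaternary C10, and no lasting stereocentre is formed; the closest known types are the palladium-catalysed γ-arylation of α,β-unsaturated ketones and the α-alkenylation of ketone enolates.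

Step 8
Reactants: 14 12-membered bis(dienone)
Product: 15 bis(enal), as 14 with each C3 as CHO cis to C10
Conditions: SeO2, 1,4-dioxane, 80 °C
Reagents that add atoms: selenium dioxide, O=[Se]=O
Why: Riley oxidation of a vinylogously activated methyl group, as known for β-methyl enones; the open C3 methyl should react ahead of the neopentyl C15 and C9 methylenes, the vinyl groups have no allylic hydrogen, and the C4=C5 geometry is kept.

Step 9
Reactants: 15 bis(enal)
Product: 16 bis(N-tosylhydrazone) of 15
Conditions: 4-methylbenzenesulfonohydrazide, THF, 23 °C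
Reagents that add atoms: 4-methylbenzenesulfonohydrazide, Cc1ccc(cc1)S(=O)(=O)NN
Why: Hydrazone condensation that should touch only the aldehydes, since both ketones are conjugated and flanked by the tertiary C11 group, and the fully substituted C5 blocks aza-Michael closure.

Step 10
Reactants: 16 bis(N-tosylhydrazone)
Product: 18 9,9′-dideoxycycloshizukaol A, via bis(diazo) macrocycle 17 (not isolated)
Conditions: LiOt-Bu, THF, 0 °C; then Rh2(OAc)4 (4 mol %), BnEt3NCl (10 mol %), 1,4-dioxane, 45 °C
Reagents that add atoms: none
Why: Bamford–Stevens loss of sulfinate gives the doubly vinylogous diazo ketone 17, and Rh2(OAc)4 turns each C3 diazo carbon into a metal-bound alkenyl carbene that adds in one concerted, suprafacial [2+1] step to the C1=C2 vinyl group held on C10. The closest known type is the intramolecular cyclopropanation of a 1,5-related alkene by an alkenyl carbene (from alkenyl diazo compounds or ring-opened cyclopropenes), which gives bicyclo[3.1.0]hex-2-enes. Because cyclopentene (C1, C3, C4, C5, C10) and cyclopropane (C1, C2, C3) share the C1–C3 bond, the C3–C1 bond closes the five-membered ring in the 5-exo sense while the C3–C2 bond closes the three-membered ring in the same event, so both rings of each half appear together and last, on the finished 12-membered ring. C1 and C3 are forced cis by the ring fusion, and their sense relative to C10 should follow from the only low-energy reactive rotamer, in which C1=C2 eclipses the pseudo-axial C10–CH3 bond and so places C2 on the methyl face. The step needs chemoselectivity for the vinyl group over 1,5-electrocyclisation to a pyrazole, carbene dimerisation and attack on the dienone; the cis placement of C3 and C10 on C4=C5, the full substitution of C5 and the slow release of 17 from its salt should secure it.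

Step 11
Reactants: 18 9,9′-dideoxycycloshizukaol A
Product: 20 cycloshizukaol A, via 9,9′-bis-epimer 19 (not isolated)
Conditions: KN(SiMe3)2, THF, −78 °C; 2-(phenylsulfonyl)-3-phenyloxaziridine; aq NH4Cl; then K2CO3 (cat.), MeOH, 23 °C
Reagents that add atoms: 2-(phenylsulfonyl)-3-phenyloxaziridine, O=S(=O)(c1ccccc1)N1OC1c1ccccc1
Why: Kinetic α′-enolate hydroxylation with an N-sulfonyloxaziridine should occur anti to the axial C10 methyl (axial 9α-alcohol 19), and α-ketol epimerisation through the enediolate should then deliver the equatorial, hydrogen-bonded 9β-alcohol, cis to CH3, while C8=O stays in conjugation.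

**Compound list**
1 | 3-methylcyclohex-2-en-1-one | CC1=CC(=O)CCC1 | starting material
2 | vinylmagnesium bromide | C=C[Mg]Br | starting material
3 | (S)-3-ethenyl-3-methylcyclohexan-1-one | O=C1C[C@@](C)(C=C)CCC1 | intermediate
4 | methyl 2-bromopropanoate (racemic) | COC(=O)C(C)Br | starting material
5 | methyl 2-[(4S)-4-ethenyl-4-methyl-2-oxocyclohexyl]propanoate (mixture at C7, C11) | COC(=O)C(C)C1CC[C@](C)(C=C)CC1=O | intermediate
6 | 2-[(4S)-4-ethenyl-4-methyl-2-oxocyclohexyl]propanoic acid (keto acid) | OC(=O)C(C)C1CC[C@](C)(C=C)CC1=O | intermediate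
7 | (6S)-6-ethenyl-3,6-dimethyl-4,5,6,7-tetrahydro-1-benzofuran-2(3H)-one | CC1C(=O)OC2=C1CC[C@](C)(C=C)C2 | intermediate
8 | 2,3-dichloroprop-1-ene | C=C(Cl)CCl | starting material
9 | (3R,6S)-3-(2-chloroprop-2-en-1-yl)-6-ethenyl-3,6-dimethyl-4,5,6,7-tetrahydro-1-benzofuran-2(3H)-one | C[C@]1(CC(Cl)=C)C(=O)OC2=C1CC[C@](C)(C=C)C2 | intermediate
10 | methyl (2R)-4-chloro-2-[(4S)-4-ethenyl-4-methyl-2-oxocyclohexyl]-2-methylpent-4-enoate (mixture at C7) | COC(=O)[C@](C)(CC(Cl)=C)C1CC[C@](C)(C=C)CC1=O | intermediate
11 | methyl (2R)-4-chloro-2-[(4S)-4-ethenyl-4-methyl-6-oxocyclohex-1-en-1-yl]-2-methylpent-4-enoate | COC(=O)[C@](C)(CC(Cl)=C)C1=CC[C@](C)(C=C)CC1=O | intermediate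
12 | linear head-to-tail dimer (one C4=C5 unit made; one free C5H2, one free 2-chloroallyl group) | C=C(Cl)C[C@@](C)(C(=O)OC)C1=C/C(=C(/C)C[C@@](C)(C(=O)OC)C2=CC[C@](C)(C=C)CC2=O)[C@](C)(C=C)CC1=O | intermediate
13 | unconjugated macrocycle (C5–H, exocyclic C4=C3H2 in each half) | COC(=O)[C@]1(C)CC(=C)C2C=C(C(=O)C[C@@]2(C)C=C)[C@](C)(C(=O)OC)CC(=C)C2C=C1C(=O)C[C@@]2(C)C=C | intermediate
14 | 12-membered bis(dienone), C3H3 cis to C10, (10S,11R,10′S,11′R) | COC(=O)[C@]1(C)C/C(C)=C2\C=C(C(=O)C[C@@]2(C)C=C)[C@](C)(C(=O)OC)C/C(C)=C2\C=C1C(=O)C[C@@]2(C)C=C | intermediate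
15 | bis(enal), C3 as CHO cis to C10 | COC(=O)[C@]1(C)C/C(C=O)=C2\C=C(C(=O)C[C@@]2(C)C=C)[C@](C)(C(=O)OC)C/C(C=O)=C2\C=C1C(=O)C[C@@]2(C)C=C | intermediate
16 | bis(N-tosylhydrazone) of 15 | COC(=O)[C@]1(C)C/C(C=NNS(=O)(=O)c3ccc(C)cc3)=C2\C=C(C(=O)C[C@@]2(C)C=C)[C@](C)(C(=O)OC)C/C(C=NNS(=O)(=O)c3ccc(C)cc3)=C2\C=C1C(=O)C[C@@]2(C)C=C | intermediate
17 | bis(diazo) macrocycle (C3H=N2 in each half) | COC(=O)[C@]1(C)C/C(C=[N+]=[N-])=C2\C=C(C(=O)C[C@@]2(C)C=C)[C@](C)(C(=O)OC)C/C(C=[N+]=[N-])=C2\C=C1C(=O)C[C@@]2(C)C=C | intermediate
18 | 9,9′-dideoxycycloshizukaol A | COC(=O)[C@]1(C)CC2=C3C=C(C(=O)C[C@@]3(C)[C@@H]3C[C@H]23)[C@](C)(C(=O)OC)CC2=C3C=C1C(=O)C[C@@]3(C)[C@@H]1C[C@H]21 | intermediate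
19 | 9,9′-bis-epi-cycloshizukaol A (9α-OH, trans to C14) | COC(=O)[C@]1(C)CC2=C3C=C(C(=O)[C@@H](O)[C@@]3(C)[C@@H]3C[C@H]23)[C@](C)(C(=O)OC)CC2=C3C=C1C(=O)[C@@H](O)[C@@]3(C)[C@@H]1C[C@H]21 | intermediate
20 | cycloshizukaol A | COC(=O)[C@]1(C)CC2=C3C=C(C(=O)[C@H](O)[C@@]3(C)[C@@H]3C[C@H]23)[C@](C)(C(=O)OC)CC2=C3C=C1C(=O)[C@H](O)[C@@]3(C)[C@@H]1C[C@H]21 | target

Total step count: 11. Longest linear sequence: 11 steps (from 1).

**Steps most likely to fail**

Step 7 (Proposed new method). Possible failures are oligomerisation in place of ring closure, coupling at the α′-carbon C9, and Heck-type capture of the alkenylpalladium species by a vinyl group. The fallback sets out from 11 and comes back at 14, using known reactions and making the same C4–C5 bond between two sp2 carbons. γ-Oxidation of 11 (dirhodium tetrakis(caprolactamate), t-BuOOH) would give the ene-dione F1. Zn in AcOH would reduce it to the 1,4-diketone F2. Kinetic enolisation at the open C6 position (KN(SiMe3)2) and N-(5-chloropyridin-2-yl)bis(trifluoromethanesulfonimide) would give the C5 enol triflate F3. Miyaura borylation (PdCl2(dppf), B2pin2, KOPh), which leaves the alkenyl chloride alone, would give the C5 alkenyl boronate F4. Suzuki–Miyaura cyclodimerisation of F4 (Pd(OAc)2, 2-dicyclohexylphosphino-2′,6′-dimethoxybiphenyl, K3PO4, high dilution) would give the macrocyclic bis(diene) F5. DBU would then move both diene units into conjugation with C8=O to reach 14.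

Step 10. Possible failures are electrocyclisation of the alkenyl diazo unit before the metal captures it, carbene dimerisation across the ring, and poor facial selectivity at the vinyl group. The fallback sets out from 16 and comes back at 18, and makes the electrocyclisation deliberate. The lithium salt of 16 is warmed without metal so that both diazo units close to the bis(spiro-3H-pyrazole) F6. F6 is isolated and then irradiated (350 nm, benzene, 20 °C). Photochemical loss of nitrogen from 3H-pyrazoles is a known source of alkenyl carbenes and their cyclopropene valence isomers, and the strain of the cyclopropene would return the carbene for the same [2+1] closure.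

Step 8. Possible failures are loss of site selectivity (attack at C15 or C9) and over-oxidation of the aldehyde. The fallback sets out from 14 and comes back at 15, and replaces the ene-type oxidation with a radical and then ionic sequence. Wohl–Ziegler bromination (NBS, dibenzoyl peroxide, PhCF3, 80 °C) would give the bis(allylic bromide) F7, and Kornblum oxidation (DMSO, NaHCO3, 60 °C) would convert it into 15.

**Further compounds**
F1 | step 7 | ene-dione | COC(=O)[C@](C)(CC(Cl)=C)C1=CC(=O)[C@](C)(C=C)CC1=O
F2 | step 7 | 1,4-diketone | COC(=O)[C@](C)(CC(Cl)=C)C1CC(=O)[C@](C)(C=C)CC1=O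
F3 | step 7 | C5 enol triflate | COC(=O)[C@](C)(CC(Cl)=C)C1C=C(OS(=O)(=O)C(F)(F)F)[C@](C)(C=C)CC1=O
F4 | step 7 | C5 alkenyl boronate | COC(=O)[C@](C)(CC(Cl)=C)C1C=C(B2OC(C)(C)C(C)(C)O2)[C@](C)(C=C)CC1=O
F5 | step 7 | macrocyclic bis(diene) | COC(=O)[C@]1(C)CC(=C)C2=CC(C(=O)C[C@@]2(C)C=C)[C@](C)(C(=O)OC)CC(=C)C2=CC1C(=O)C[C@@]2(C)C=C
F6 | step 10 | bis(spiro-3H-pyrazole) | COC(=O)[C@]1(C)CC2=CN=NC23C=C(C(=O)C[C@@]3(C)C=C)[C@](C)(C(=O)OC)CC2=CN=NC23C=C1C(=O)C[C@@]3(C)C=C
F7 | step 8 | bis(allylic bromide) | COC(=O)[C@]1(C)C/C(CBr)=C2\C=C(C(=O)C[C@@]2(C)C=C)[C@](C)(C(=O)OC)C/C(CBr)=C2\C=C1C(=O)C[C@@]2(C)C=C
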